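**Strategy.** The plan rests on making the furan last and cutting its C3–C4 bond: O1, C2 and C3 (with the side chain) derive from a 2-alkylated allylic alcohol, C4 and C5 from an acrolein methyl acetal. The furan is substituted at C3 only, so one ruthenium-catalysed ring-closing metathesis between the acetal vinyl group (the only monosubstituted alkene) and the neighbouring 1,1-disubstituted alkene, followed in the same flask by acid-induced loss of methanol, closes and aromatises the ring. The precursor is the allyl vinyl mixed methyl acetal of the complete (Z)-enoate methyl ester, already carrying the (R)-stereocentre and the polyene arm; no furan is present during the organometallic steps.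

Key step: step 19

Remarks on the chemistry:
- The stereocentre is a tertiary CH, so the copper-catalysed SN2′ step needs a linear E-allylic electrophile with the whole C15 tail on its γ-carbon. A neryl electrophile itself would give a quaternary, methyl-bearing centre, so nerol is first extended to the C18 phosphate 15.
- Assumption: in step 8 the enantiomer of the NHC ligand is the one that gives (S)-17; should a test run show the opposite sense, the mirror-image ligand is used. (S)-17 has the spatial arrangement of the (R)-centre of the target; only the CIP priorities change.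
- The acetal carbon of 37 and 38 forms as a mixture of epimers; both converge in step 19.

**Step 1**
Reactants: 1 nerol
Product: 2 neryl bromide
Conditions: PBr3, Et2O, −20 → 0 °C
Reagents that add atoms: phosphorus tribromide, BrP(Br)Br
Why: SN2 displacement of the phosphite-activated primary allylic hydroxyl by bromide at low temperature (alcohol-to-bromide conversion with PBr3) should keep the Z-alkene and avoid allylic transposition.

**Step 2**
Reactants: 2 neryl bromide; 3 1-(trimethylsilyl)propyne
Product: 6 (5Z)-6,10-dimethylundeca-5,9-dien-1-yne, via lithiated silylpropyne 4 (not isolated), via silyl enyne 5 (not isolated)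
Conditions: n-BuLi, THF, −78 °C; 2, −78 °C → rt; then MeOH, K2CO3 (cat.), rt
Reagents that add atoms: none
Why: Propargylic lithiation of the silyl-capped propyne and SN2 alkylation by the primary allylic bromide join the C3 unit to the neryl unit, and methanolysis of the C–Si bond in the same flask frees the terminal alkyne (propargyl anion alkylation, then protodesilylation).

**Step 3**
Reactants: 6 (5Z)-6,10-dimethylundeca-5,9-dien-1-yne
Product: 9 (2E,6Z)-farnesol, via alkenylalane 7 (not isolated), via lithium alanate 8 (not isolated)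
Conditions: AlMe3, Cp2ZrCl2 (cat.), CH2Cl2, 0 °C → rt; n-BuLi, THF/hexane, −78 → 0 °C; (CH2O)n, rt; aq. NH4Cl
Reagents that add atoms: trimethylaluminium, C[Al](C)C; paraformaldehyde (as formaldehyde), C=O
Why: Zirconium-catalysed syn-methylalumination of the terminal alkyne (Negishi carboalumination) puts methyl on the internal and aluminium on the terminal carbon, which fixes the E-trisubstituted alkene, and the derived alanate is hydroxymethylated by formaldehyde with retention.

**Step 4**
Reactants: 9 (2E,6Z)-farnesol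
Product: 10 (2E,6Z)-farnesyl bromide
Conditions: PBr3, Et2O, −20 → 0 °C
Reagents that add atoms: phosphorus tribromide, BrP(Br)Br
Why: The same SN2 bromination of a primary allylic alcohol as in step 1 should give the bromide with both alkene geometries intact.

**Step 5**
Reactants: 10 (2E,6Z)-farnesyl bromide; 11 propargyl alcohol
Product: 12 (5E,9Z)-6,10,14-trimethylpentadeca-5,9,13-trien-2-yn-1-ol
Conditions: CuI (cat.), K2CO3, n-Bu4NI (cat.), DMF, rt
Reagents that add atoms: none
Why: The copper acetylide formed under carbonate is alkylated by the primary allylic bromide at its unsubstituted terminus (copper-catalysed alkyne–allyl halide coupling), giving the skipped enyne while the free hydroxyl stays unalkylated.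

**Step 6**
Reactants: 12 (5E,9Z)-6,10,14-trimethylpentadeca-5,9,13-trien-2-yn-1-ol
Product: 14 (2E,5E,9Z)-6,10,14-trimethylpentadeca-2,5,9,13-tetraen-1-ol, via cyclic alkenylalanate 13 (not isolated)
Conditions: NaAlH2(OCH2CH2OMe)2, THF, 0 °C → rt; aq. potassium sodium tartrate
Reagents that add atoms: none
Why: Hydroxyl-directed anti-hydroalumination of the propargylic alcohol and protonolysis of the vinyl–aluminium bond should give only the E-allylic alcohol, the isolated alkenes being inert to the hydride.

**Step 7**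
Reactants: 14 (2E,5E,9Z)-6,10,14-trimethylpentadeca-2,5,9,13-tetraen-1-ol
Product: 15 diethyl (2E,5E,9Z)-6,10,14-trimethylpentadeca-2,5,9,13-tetraen-1-yl phosphate
Conditions: (EtO)2P(O)Cl, Et3N, DMAP (cat.), CH2Cl2, 0 °C
Reagents that add atoms: diethyl chlorophosphate, CCOP(=O)(Cl)OCC
Why: O-Phosphorylation of the primary alcohol under nucleophilic catalysis installs the leaving group used in copper-catalysed allylic substitution.

**Step 8**
Reactants: 15 diethyl (2E,5E,9Z)-6,10,14-trimethylpentadeca-2,5,9,13-tetraen-1-yl phosphate; 16 isopropenylboronic acid pinacol ester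
Product: 17 (3S,5E,9Z)-6,10,14-trimethyl-3-(prop-1-en-2-yl)pentadeca-1,5,9,13-tetraene
Conditions: CuCl (5 mol %), enantiopure sulfonate-bearing imidazolinium salt (NHC precursor, 5.5 mol %), NaOMe, THF, 60 °C
Reagents that add atoms: none
Why: In this NHC–copper-catalysed enantioselective allylic substitution, methoxide activates the boronate, isopropenyl passes to copper and is delivered SN2′ to C3 of the E-allylic phosphate, the chiral sulfonate-bridged carbene choosing the alkene face and so setting the (S)-configured tertiary centre, while the trisubstituted alkenes are spectators.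

**Step 9**
Reactants: 17 (3S,5E,9Z)-6,10,14-trimethyl-3-(prop-1-en-2-yl)pentadeca-1,5,9,13-tetraene
Product: 19 (3S,5E,9Z)-6,10,14-trimethyl-3-(prop-1-en-2-yl)pentadeca-5,9,13-trien-1-ol, via trialkylborane 18 (not isolated)
Conditions: BH3·SMe2, 2-methylbut-2-ene, THF, 0 °C (gives Sia2BH); 17, 0 °C; then NaOH, H2O2, 0 °C → rt
Reagents that add atoms: hydrogen peroxide, OO
Why: Hydroboration–oxidation with the bulky dialkylborane is expected to take the monosubstituted vinyl group in preference to the more hindered isopropenyl and trisubstituted alkenes and to place boron on the terminal carbon, so that oxidation with retention gives the primary alcohol without touching the stereocentre.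

**Step 10**
Reactants: 19 (3S,5E,9Z)-6,10,14-trimethyl-3-(prop-1-en-2-yl)pentadeca-5,9,13-trien-1-ol
Product: 20 (3S,5E,9Z)-1-iodo-6,10,14-trimethyl-3-(prop-1-en-2-yl)pentadeca-5,9,13-triene
Conditions: I2, PPh3, imidazole, CH2Cl2, 0 °C → rt
Reagents that add atoms: iodine, II
Why: Appel-type iodination (displacement of the oxyphosphonium group by iodide) converts the primary alcohol to the iodide under neutral conditions that leave the polyene alone.

**Step 11**
Reactants: 21 2-methylenepropane-1,3-diol
Product: 23 2-{[(tert-butyldimethylsilyl)oxy]methyl}prop-2-en-1-ol, via monosodium alkoxide 22 (not isolated)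
Conditions: NaH (1 equiv), THF, 0 °C → rt; TBSCl
Reagents that add atoms: tert-butyldimethylsilyl chloride, CC(C)(C)[Si](C)(C)Cl
Why: One equivalent of NaH gives the sparingly soluble monosodium alkoxide, which is silylated once (monosilylation of a symmetrical diol through its monoalkoxide).

**Step 12**
Reactants: 23 2-{[(tert-butyldimethylsilyl)oxy]methyl}prop-2-en-1-ol; 24 triethyl orthoacetate
Product: 27 ethyl 4-{[(tert-butyldimethylsilyl)oxy]methyl}pent-4-enoate, via mixed orthoester 25 (not isolated), via ketene acetal 26 (not isolated)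
Conditions: EtCO2H (cat.), neat MeC(OEt)3, 140 °C, EtOH distilled off
Reagents that add atoms: none
Why: In this Johnson–Claisen rearrangement, acid-catalysed exchange and loss of ethanol give the ketene acetal, whose [3,3]-sigmatropic shift transfers the two-carbon ester unit to the methylene terminus and regenerates a 1,1-disubstituted alkene carrying the silyloxymethyl group.

**Step 13**
Reactants: 27 ethyl 4-{[(tert-butyldimethylsilyl)oxy]methyl}pent-4-enoate
Product: 29 4-{[(tert-butyldimethylsilyl)oxy]methyl}pent-4-enal, via aluminium hemiacetal 28 (not isolated)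
Conditions: i-Bu2AlH (1.05 equiv), CH2Cl2, −78 °C; aq. potassium sodium tartrate
Reagents that add atoms: none
Why: Partial reduction of the ester with one equivalent of i-Bu2AlH at −78 °C stops at the tetrahedral aluminium hemiacetal, which releases the aldehyde on work-up.

**Step 14**
Reactants: 29 4-{[(tert-butyldimethylsilyl)oxy]methyl}pent-4-enal
Product: 30 tert-butyl[(6,6-dibromo-2-methylidenehex-5-en-1-yl)oxy]dimethylsilane
Conditions: CBr4, PPh3, Zn, CH2Cl2, rt; then 29, 0 °C → rt
Reagents that add atoms: carbon tetrabromide, BrC(Br)(Br)Br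
Why: Wittig-type dibromomethylenation of the unhindered aldehyde (first stage of the Corey–Fuchs sequence) with the ylide made from CBr4, PPh3 and zinc proceeds without acid and should spare the allylic silyl ether.

**Step 15**
Reactants: 20 (3S,5E,9Z)-1-iodo-6,10,14-trimethyl-3-(prop-1-en-2-yl)pentadeca-5,9,13-triene; 30 tert-butyl[(6,6-dibromo-2-methylidenehex-5-en-1-yl)oxy]dimethylsilane
Product: 32 tert-butyl{[(5Z,9R,11E,15Z)-6-bromo-12,16,20-trimethyl-2-methylidene-9-(prop-1-en-2-yl)henicosa-5,11,15,19-tetraen-1-yl]oxy}dimethylsilane, via alkylzinc iodide 31 (not isolated)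
Conditions: Zn dust, LiCl, THF, 40 °C; then 30 (slight excess), PdCl2(DPEphos) (5 mol %), THF/DMF, 0 °C → rt
Reagents that add atoms: none
Why: LiCl-promoted zinc insertion gives the primary alkylzinc iodide with the stereocentre untouched, and the trans-selective Negishi monoalkylation of the 1,1-dibromoalkene takes place at the less hindered bromine trans to the alkyl chain, so the new alkyl group ends up trans and the remaining bromine cis to that chain.

**Step 16**
Reactants: 32 tert-butyl{[(5Z,9R,11E,15Z)-6-bromo-12,16,20-trimethyl-2-methylidene-9-(prop-1-en-2-yl)henicosa-5,11,15,19-tetraen-1-yl]oxy}dimethylsilane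
Product: 34 methyl (2Z)-6-{[(tert-butyldimethylsilyl)oxy]methyl}-2-[(3R,5E,9Z)-6,10,14-trimethyl-3-(prop-1-en-2-yl)pentadeca-5,9,13-trien-1-yl]hepta-2,6-dienoate, via alkenyllithium 33 (not isolated)
Conditions: t-BuLi (2 equiv), Et2O, −78 °C; ClCO2Me, −78 → 0 °C
Reagents that add atoms: methyl chloroformate, COC(=O)Cl
Why: Bromine–lithium exchange with retention of alkene geometry at −78 °C and acylation of the configurationally stable alkenyllithium by methyl chloroformate put the ester cis to the chain, which is the Z-enoate.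

**Step 17**
Reactants: 34 methyl (2Z)-6-{[(tert-butyldimethylsilyl)oxy]methyl}-2-[(3R,5E,9Z)-6,10,14-trimethyl-3-(prop-1-en-2-yl)pentadeca-5,9,13-trien-1-yl]hepta-2,6-dienoate
Product: 35 methyl (2Z)-6-(hydroxymethyl)-2-[(3R,5E,9Z)-6,10,14-trimethyl-3-(prop-1-en-2-yl)pentadeca-5,9,13-trien-1-yl]hepta-2,6-dienoate
Conditions: HF·pyridine, pyridine, THF, 0 °C → rt
Reagents that add atoms: none
Why: Fluoride cleavage of the primary allylic silyl ether under buffered, non-basic conditions (desilylation) should leave the Z-enoate and the polyene unchanged.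

**Step 18**
Reactants: 35 methyl (2Z)-6-(hydroxymethyl)-2-[(3R,5E,9Z)-6,10,14-trimethyl-3-(prop-1-en-2-yl)pentadeca-5,9,13-trien-1-yl]hepta-2,6-dienoate; 36 methoxyallene
Product: 37 methyl (2Z)-6-{[(1-methoxyprop-2-en-1-yl)oxy]methyl}-2-[(3R,5E,9Z)-6,10,14-trimethyl-3-(prop-1-en-2-yl)pentadeca-5,9,13-trien-1-yl]hepta-2,6-dienoate
Conditions: Pd(OAc)2 (5 mol %), dppp, Et3N, MeCN, rt
Reagents that add atoms: none
Why: Palladium-catalysed hydroalkoxylation of the alkoxyallene, in which the alcohol adds to the oxygen-bearing terminus of the methoxy-substituted π-allyl palladium intermediate, gives the acrolein-type mixed acetal under basic conditions; the new acetal centre forms as both epimers, which does not matter because step 19 destroys it.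

**Step 19**
Reactants: 37 methyl (2Z)-6-{[(1-methoxyprop-2-en-1-yl)oxy]methyl}-2-[(3R,5E,9Z)-6,10,14-trimethyl-3-(prop-1-en-2-yl)pentadeca-5,9,13-trien-1-yl]hepta-2,6-dienoate
Product: 39 methyl (2Z)-5-(furan-3-yl)-2-[(3R,5E,9Z)-6,10,14-trimethyl-3-(prop-1-en-2-yl)pentadeca-5,9,13-trien-1-yl]pent-2-enoate, via methoxydihydrofuran 38 (not isolated)
Conditions: second-generation Grubbs catalyst (H2IMes)(PCy3)Cl2Ru=CHPh (5 mol %), CH2Cl2 (dilute), 40 °C; then pyridinium p-toluenesulfonate (cat.), rt
Reagents that add atoms: none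
Why: The ruthenium benzylidene exchanges onto the acetal vinyl group, and the resulting alkylidene undergoes [2+2] cycloaddition with the 1,1-disubstituted alkene five atoms away and cycloreversion with loss of ethene, which forms the C3–C4 bond of the later furan. The closest known reaction type is ring-closing metathesis of allyl acrolein-type mixed acetals to 2-methoxy-2,5-dihydrofurans followed by acid-promoted aromatisation to furans. The single ring is closed as a five-membered oxacycle by alkene–alkene metathesis between the two terminal alkenes, the most favourable ring size open to the substrate. No stereocentre is created: the acetal carbon, present as both epimers, is ionised by the pyridinium salt to an oxocarbenium ion that loses the C2 proton, so both epimers give the same aromatic ring. The step needs chemoselectivity among seven alkenes, which is secured because initiation is fast only at the one monosubstituted alkene, five-membered closure under dilution outruns medium-ring or intermolecular events, and the other alkenes are trisubstituted, conjugated to the ester or a hindered isopropenyl group. The weak acid is chosen so that neither the polyene nor the Z-enoate is protonated.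

**Step 20**
Reactants: 39 methyl (2Z)-5-(furan-3-yl)-2-[(3R,5E,9Z)-6,10,14-trimethyl-3-(prop-1-en-2-yl)pentadeca-5,9,13-trien-1-yl]pent-2-enoate
Product: 41 (2Z)-5-(furan-3-yl)-2-[(3R,5E,9Z)-6,10,14-trimethyl-3-(prop-1-en-2-yl)pentadeca-5,9,13-trien-1-yl]pent-2-enoic acid, via lithium carboxylate 40 (not isolated)
Conditions: LiOH, THF/MeOH/H2O, rt → 40 °C; then aq. HCl to pH 4, 0 °C
Reagents that add atoms: lithium hydroxide, [Li+].[OH-]
Why: Saponification of the methyl ester by hydroxide (acyl–oxygen cleavage) and mild acidification should give the acid, since the furan, the Z-enoate and the allylic stereocentre tolerate aqueous base at this temperature.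

**Compound list**

1 | nerol, (2Z)-3,7-dimethylocta-2,6-dien-1-ol | CC(C)=CCC/C(C)=C\CO | starting material
2 | neryl bromide, (2Z)-1-bromo-3,7-dimethylocta-2,6-diene | CC(C)=CCC/C(C)=C\CBr | intermediate
3 | 1-(trimethylsilyl)propyne | CC#C[Si](C)(C)C | starting material
4 | 3-lithio-1-(trimethylsilyl)propyne | [Li]CC#C[Si](C)(C)C | intermediate (not isolated)
5 | [(5Z)-6,10-dimethylundeca-5,9-dien-1-yn-1-yl]trimethylsilane | C[Si](C)(C)C#CCC/C=C(/C)CCC=C(C)C | intermediate (not isolated)
6 | (5Z)-6,10-dimethylundeca-5,9-dien-1-yne | C#CCC/C=C(/C)CCC=C(C)C | intermediate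
7 | dimethyl[(1E,5Z)-2,6,10-trimethylundeca-1,5,9-trien-1-yl]alane | C[Al](C)/C=C(\C)CC/C=C(/C)CCC=C(C)C | intermediate (not isolated)
8 | lithium butyl(dimethyl)[(1E,5Z)-2,6,10-trimethylundeca-1,5,9-trien-1-yl]aluminate | [Li+].CCCC[Al-](C)(C)/C=C(\C)CC/C=C(/C)CCC=C(C)C | intermediate (not isolated)
9 | (2E,6Z)-farnesol, (2E,6Z)-3,7,11-trimethyldodeca-2,6,10-trien-1-ol | OC/C=C(\C)CC/C=C(/C)CCC=C(C)C | intermediate
10 | (2E,6Z)-farnesyl bromide | BrC/C=C(\C)CC/C=C(/C)CCC=C(C)C | intermediate
11 | propargyl alcohol, prop-2-yn-1-ol | C#CCO | starting material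
12 | (5E,9Z)-6,10,14-trimethylpentadeca-5,9,13-trien-2-yn-1-ol | OCC#CC/C=C(\C)CC/C=C(/C)CCC=C(C)C | intermediate
13 | sodium cyclic alkenylalanate: five-membered O–Al–C=C–CH2 ring, aluminium carrying two 2-methoxyethoxy groups, the C13 chain on the aluminium-bound alkene carbon | [Na+].COCCO[Al-]1(OCCOC)OCC=C1C/C=C(\C)CC/C=C(/C)CCC=C(C)C | intermediate (not isolated)
14 | (2E,5E,9Z)-6,10,14-trimethylpentadeca-2,5,9,13-tetraen-1-ol | OC/C=C/C/C=C(\C)CC/C=C(/C)CCC=C(C)C | intermediate
15 | diethyl (2E,5E,9Z)-6,10,14-trimethylpentadeca-2,5,9,13-tetraen-1-yl phosphate | CCOP(=O)(OCC)OC/C=C/C/C=C(\C)CC/C=C(/C)CCC=C(C)C | intermediate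
16 | isopropenylboronic acid pinacol ester | C=C(C)B1OC(C)(C)C(C)(C)O1 | starting material
17 | (3S,5E,9Z)-6,10,14-trimethyl-3-(prop-1-en-2-yl)pentadeca-1,5,9,13-tetraene | C=C(C)[C@@H](C/C=C(\C)CC/C=C(/C)CCC=C(C)C)C=C | intermediate
18 | bis(3-methylbutan-2-yl)borane adduct of 17 at its terminal vinyl carbon (stereocentre and alkenes as in 17) | C=C(C)[C@@H](C/C=C(\C)CC/C=C(/C)CCC=C(C)C)CCB(C(C)C(C)C)C(C)C(C)C | intermediate (not isolated)
19 | (3S,5E,9Z)-6,10,14-trimethyl-3-(prop-1-en-2-yl)pentadeca-5,9,13-trien-1-ol | C=C(C)[C@@H](C/C=C(\C)CC/C=C(/C)CCC=C(C)C)CCO | intermediate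
20 | (3S,5E,9Z)-1-iodo-6,10,14-trimethyl-3-(prop-1-en-2-yl)pentadeca-5,9,13-triene | C=C(C)[C@@H](C/C=C(\C)CC/C=C(/C)CCC=C(C)C)CCI | intermediate
21 | 2-methylenepropane-1,3-diol | C=C(CO)CO | starting material
22 | sodium 2-(hydroxymethyl)prop-2-en-1-olate | [Na+].[O-]CC(=C)CO | intermediate (not isolated)
23 | 2-{[(tert-butyldimethylsilyl)oxy]methyl}prop-2-en-1-ol | C=C(CO)CO[Si](C)(C)C(C)(C)C | intermediate
24 | triethyl orthoacetate | CCOC(C)(OCC)OCC | starting material
25 | mixed orthoester, 1,1-diethoxyethyl ether of 23 | CCOC(C)(OCC)OCC(=C)CO[Si](C)(C)C(C)(C)C | intermediate (not isolated)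
26 | ketene acetal, 1-ethoxyvinyl ether of 23 | C=C(OCC)OCC(=C)CO[Si](C)(C)C(C)(C)C | intermediate (not isolated)
27 | ethyl 4-{[(tert-butyldimethylsilyl)oxy]methyl}pent-4-enoate | CCOC(=O)CCC(=C)CO[Si](C)(C)C(C)(C)C | intermediate
28 | diisobutylaluminium hemiacetal of 27 | CCOC(CCC(=C)CO[Si](C)(C)C(C)(C)C)O[Al](CC(C)C)CC(C)C | intermediate (not isolated)
29 | 4-{[(tert-butyldimethylsilyl)oxy]methyl}pent-4-enal | O=CCCC(=C)CO[Si](C)(C)C(C)(C)C | intermediate
30 | tert-butyl[(6,6-dibromo-2-methylidenehex-5-en-1-yl)oxy]dimethylsilane | BrC(Br)=CCCC(=C)CO[Si](C)(C)C(C)(C)C | intermediate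
31 | [(3S,5E,9Z)-6,10,14-trimethyl-3-(prop-1-en-2-yl)pentadeca-5,9,13-trien-1-yl]zinc iodide | C=C(C)[C@@H](C/C=C(\C)CC/C=C(/C)CCC=C(C)C)CC[Zn]I | intermediate (not isolated)
32 | tert-butyl{[(5Z,9R,11E,15Z)-6-bromo-12,16,20-trimethyl-2-methylidene-9-(prop-1-en-2-yl)henicosa-5,11,15,19-tetraen-1-yl]oxy}dimethylsilane (Br cis to the silyloxy-bearing chain) | C=C(C)[C@@H](C/C=C(\C)CC/C=C(/C)CCC=C(C)C)CC/C(Br)=C/CCC(=C)CO[Si](C)(C)C(C)(C)C | intermediate
33 | alkenyllithium from 32 (Li in place of Br, same geometry) | C=C(C)[C@@H](C/C=C(\C)CC/C=C(/C)CCC=C(C)C)CC/C([Li])=C/CCC(=C)CO[Si](C)(C)C(C)(C)C | intermediate (not isolated)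
34 | methyl (2Z)-6-{[(tert-butyldimethylsilyl)oxy]methyl}-2-[(3R,5E,9Z)-6,10,14-trimethyl-3-(prop-1-en-2-yl)pentadeca-5,9,13-trien-1-yl]hepta-2,6-dienoate | C=C(C)[C@@H](C/C=C(\C)CC/C=C(/C)CCC=C(C)C)CC/C(=C/CCC(=C)CO[Si](C)(C)C(C)(C)C)C(=O)OC | intermediate
35 | methyl (2Z)-6-(hydroxymethyl)-2-[(3R,5E,9Z)-6,10,14-trimethyl-3-(prop-1-en-2-yl)pentadeca-5,9,13-trien-1-yl]hepta-2,6-dienoate | C=C(C)[C@@H](C/C=C(\C)CC/C=C(/C)CCC=C(C)C)CC/C(=C/CCC(=C)CO)C(=O)OC | intermediate
36 | methoxyallene | COC=C=C | starting material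
37 | methyl (2Z)-6-{[(1-methoxyprop-2-en-1-yl)oxy]methyl}-2-[(3R,5E,9Z)-6,10,14-trimethyl-3-(prop-1-en-2-yl)pentadeca-5,9,13-trien-1-yl]hepta-2,6-dienoate (either acetal epimer) | C=C(C)[C@@H](C/C=C(\C)CC/C=C(/C)CCC=C(C)C)CC/C(=C/CCC(=C)COC(OC)C=C)C(=O)OC | intermediate
38 | methyl (2Z)-5-(5-methoxy-2,5-dihydrofuran-3-yl)-2-[(3R,5E,9Z)-6,10,14-trimethyl-3-(prop-1-en-2-yl)pentadeca-5,9,13-trien-1-yl]pent-2-enoate (either acetal epimer) | C=C(C)[C@@H](C/C=C(\C)CC/C=C(/C)CCC=C(C)C)CC/C(=C/CCC1=CC(OC)OC1)C(=O)OC | intermediate (not isolated)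
39 | methyl (2Z)-5-(furan-3-yl)-2-[(3R,5E,9Z)-6,10,14-trimethyl-3-(prop-1-en-2-yl)pentadeca-5,9,13-trien-1-yl]pent-2-enoate | C=C(C)[C@@H](C/C=C(\C)CC/C=C(/C)CCC=C(C)C)CC/C(=C/CCc1ccoc1)C(=O)OC | intermediate
40 | lithium salt of 41 | [Li+].C=C(C)[C@@H](C/C=C(\C)CC/C=C(/C)CCC=C(C)C)CC/C(=C/CCc1ccoc1)C(=O)[O-] | intermediate (not isolated)
41 | (2Z)-5-(furan-3-yl)-2-[(3R,5E,9Z)-6,10,14-trimethyl-3-(prop-1-en-2-yl)pentadeca-5,9,13-trien-1-yl]pent-2-enoic acid | C=C(C)[C@@H](C/C=C(\C)CC/C=C(/C)CCC=C(C)C)CC/C(=C/CCc1ccoc1)C(=O)O | target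

**Totals**
Total step count: 20.
Longest linear sequence: 16 steps (steps 1–10, then 15–20); steps 11–14 make the second coupling partner.

**Steps most likely to fail**

Step 19. What may go wrong: the ruthenium alkylidene may be held unproductively by the acetal oxygens or engage other alkenes intermolecularly, or the acetal may ionise and hydrolyse before the ring has closed. Fallback (furan present from the start, sets out from iodide 20, returns at ester 39): 3-bromofuran is lithiated (n-BuLi, THF, −78 °C) and added to oxetane with BF3·OEt2 to give 3-(furan-3-yl)propan-1-ol F7. Dess–Martin oxidation (NaHCO3, CH2Cl2) gives 3-(furan-3-yl)propanal F8, and CBr4/PPh3/Zn converts it to 3-(4,4-dibromobut-3-en-1-yl)furan F9. Negishi coupling of F9 with the zinc reagent 31 (from 20 as in step 15, PdCl2(DPEphos)) gives the (Z)-bromoalkene 3-[(3Z,7R,9E,13Z)-4-bromo-10,14,18-trimethyl-7-(prop-1-en-2-yl)nonadeca-3,9,13,17-tetraen-1-yl]furan F10. Palladium-catalysed methoxycarbonylation of F10 (Pd(OAc)2, Xantphos, CO, MeOH, Et3N, 70 °C) gives 39, which continues with step 20.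

Step 8. What may go wrong: incomplete branch selectivity (SN2 against SN2′) or weak enantiofacial discrimination when the isopropenyl–copper species is transferred to a purely aliphatic phosphate. Fallback (auxiliary-controlled alkylation, sets out from bromide 10, returns at alcohol 19): mono-tert-butyl succinate, as its pivaloyl mixed anhydride, acylates lithiated (S)-4-benzyl-1,3-oxazolidin-2-one to give tert-butyl 4-[(4S)-4-benzyl-2-oxo-1,3-oxazolidin-3-yl]-4-oxobutanoate F1. Its sodium enolate (NaN(SiMe3)2, THF, −78 °C) is alkylated by 10 on the face away from the benzyl group to give the (S)-configured imide F2. AlMe3/MeONHMe·HCl gives the Weinreb amide F3 and returns the auxiliary, and MeMgBr gives the methyl ketone F4. Non-basic methylenation (Zn, CH2Br2, TiCl4) gives the isopropenyl tert-butyl ester F5, and LiAlH4 reduces it to 19.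

Step 15. What may go wrong: a second oxidative addition at the remaining C–Br bond (double alkylation), β-hydride elimination from the alkylpalladium intermediate, or loss of trans-selectivity. Fallback (Z-selective olefination, sets out from iodide 20 and aldehyde 29, returns at ester 34): methyl bis(2,2,2-trifluoroethyl)phosphonoacetate is alkylated with 20 (NaH, DMSO) to give the α-alkylated phosphonate methyl (5R,7E,11Z)-2-[bis(2,2,2-trifluoroethoxy)phosphoryl]-8,12,16-trimethyl-5-(prop-1-en-2-yl)heptadeca-7,11,15-trienoate F6 (both α-epimers). Still–Gennari olefination of 29 with F6 (KN(SiMe3)2, 18-crown-6, THF, −78 °C) should give the Z-enoate 34 directly, bypassing 30–33.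

**Further compounds**

F7 | step 19 | 3-(furan-3-yl)propan-1-ol | OCCCc1ccoc1
F8 | step 19 | 3-(furan-3-yl)propanal | O=CCCc1ccoc1
F9 | step 19 | 3-(4,4-dibromobut-3-en-1-yl)furan | BrC(Br)=CCCc1ccoc1
F10 | step 19 | 3-[(3Z,7R,9E,13Z)-4-bromo-10,14,18-trimethyl-7-(prop-1-en-2-yl)nonadeca-3,9,13,17-tetraen-1-yl]furan | C=C(C)[C@@H](C/C=C(\C)CC/C=C(/C)CCC=C(C)C)CC/C(Br)=C/CCc1ccoc1
F1 | step 8 | tert-butyl 4-[(4S)-4-benzyl-2-oxo-1,3-oxazolidin-3-yl]-4-oxobutanoate | O=C1OC[C@H](Cc2ccccc2)N1C(=O)CCC(=O)OC(C)(C)C
F2 | step 8 | tert-butyl (3S,5E,9Z)-3-{[(4S)-4-benzyl-2-oxo-1,3-oxazolidin-3-yl]carbonyl}-6,10,14-trimethylpentadeca-5,9,13-trienoate | O=C1OC[C@H](Cc2ccccc2)N1C(=O)[C@@H](C/C=C(\C)CC/C=C(/C)CCC=C(C)C)CC(=O)OC(C)(C)C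
F3 | step 8 | tert-butyl (3S,5E,9Z)-3-[methoxy(methyl)carbamoyl]-6,10,14-trimethylpentadeca-5,9,13-trienoate | CON(C)C(=O)[C@@H](C/C=C(\C)CC/C=C(/C)CCC=C(C)C)CC(=O)OC(C)(C)C
F4 | step 8 | tert-butyl (3S,5E,9Z)-3-acetyl-6,10,14-trimethylpentadeca-5,9,13-trienoate | CC(=O)[C@@H](C/C=C(\C)CC/C=C(/C)CCC=C(C)C)CC(=O)OC(C)(C)C
F5 | step 8 | tert-butyl (3S,5E,9Z)-6,10,14-trimethyl-3-(prop-1-en-2-yl)pentadeca-5,9,13-trienoate | C=C(C)[C@@H](C/C=C(\C)CC/C=C(/C)CCC=C(C)C)CC(=O)OC(C)(C)C
F6 | step 15 | methyl (5R,7E,11Z)-2-[bis(2,2,2-trifluoroethoxy)phosphoryl]-8,12,16-trimethyl-5-(prop-1-en-2-yl)heptadeca-7,11,15-trienoate | C=C(C)[C@@H](C/C=C(\C)CC/C=C(/C)CCC=C(C)C)CCC(C(=O)OC)P(=O)(OCC(F)(F)F)OCC(F)(F)F
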